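The earlier runs and the new flask are simulated with constants of no real substance.

Friday's run ended at 30.0 % electrophile and 60.0 % product, so 10.0 % of the charge had gone elsewhere, as much as the protic impurity's 10.0 % of the electrophile charge.

| flask | electrophile | nucleophile | free base | protic impurity | remark | time |
|---|---|---|---|---|---|---|
| Friday's | 0.10 M (fed, over 3.0 min) | 1 equiv | 0.15 equiv | 0.010 M | run made earlier; the fed solution adds 1.0 times the starting volume |  |
| Saturday's | 0.10 M (fed, over 3.0 min) | 1 equiv | 0.22 equiv | 0.010 M | run made earlier; the fed solution adds 1.0 times the starting volume |  |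
| Monday's | 0.15 M (fed, over 3.0 min) | 1 equiv | 0.30 equiv | 0.010 M | run made earlier; the fed solution adds 1.0 times the starting volume |  |
| flask | 0.10 M (fed, over 3.0 min) | 1.00 equiv | 0.300 equiv | 0.0100 M | the fed solution adds 1.0 times the starting volume | 15 min |

| run | time / min | electrophile / % | product / % |
|---|---|---|---|
| Friday's | 1.33 | 25.1 | 14.6 |
| Friday's | 3.00 | 54.1 | 37.3 |
| Friday's | 6.00 | 37.6 | 52.4 |
| Friday's | 15.0 | 30.0 | 60.0 |
| Saturday's | 4.00 | 43.6 | 47.1 |
| Saturday's | 8.00 | 31.6 | 58.6 |
| Saturday's | 12.0 | 28.3 | 60.7 |
| Saturday's | 15.0 | 27.3 | 62.9 |
| Monday's | 2.00 | 30.5 | 30.8 |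
| Monday's | 5.00 | 34.0 | 59.4 |
| Monday's | 10.0 | 27.6 | 65.3 |
| Monday's | 15.0 | 25.7 | 67.0 |

(scatter of a reading: 0.3 percentage points)

- charges are per starting volume, the dose included; the dosed solution carries all of it
- percentages count the whole charge, also what has not yet gone in
- the earlier runs do not show how much of nucleophile is bound; that part of a forecast is a guess

- part of the electrophile that has reacted at 15 min
- share of the unused nucleophile that is free and not bound as protonated nucleophile, at 15 min

My own reckoning supposes that each product sets one acid free, taken first by free base and then by nucleophile. Past the base, nucleophile acts as limiting reagent at two per product, and the even split comes at half of nucleophile plus free base. That split plus the impurity's share is the acid line, and for this flask 75.0 %.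

The line serves as the bound from below, since the reacted part at 15.0 min stood above it in the earlier runs: by 2.5 percentage points on Friday, 1.7 points on Saturday and 2.6 points on Monday. Monday's excess, added to the line, gives a bound from above of 77.6 %. At the flask's electrophile charge, the excess read smaller on Saturday than on Friday, with more free base, so Saturday's excess tightens that bound to 76.7 %.

The forecast, 76.5 % (75 % to 78 %) reacted and 8 % (3 % to 22 %) free, puts its reacted part between 75.0 % and 76.7 %, with its own grounds in “Each unit of base buys about 0.4–0.5 units of product”.

The flask gives 75.8 % reacted, with 7.94 % of the unused nucleophile free.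

    electrophile + nucleophile → acid set free + product (k = 0.180 M⁻¹ s⁻¹)
    nucleophile + acid set free ⇌ protonated nucleophile, settled at all times (K = 5200 M⁻¹)
    acid set free + free base ⇌ salt of the base, settled at all times (K = 76000 M⁻¹)
    electrophile + protic impurity → quenched substrate (k = 0.670 M⁻¹ s⁻¹)

At 15.0 min the flask holds 65.8 % product and 10.0 % quenched substrate, with 0.587 % of the free base still free, and its reacted part stands 0.80 points above the acid line. The neighbour charged with 0.180 equiv of free base has an acid line of 69.0 % and reaches 71.0 %, which is 2 points above it.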